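Cuts (C1 lactone C=O, C2 H2, C3 H–C–OO, C4 C(CH3)–O-lactone, C5 H2, C6 C(CH3)(C16H33)–OO): first C5–H and C4–O (deiodination, iodolactonisation), then C4=C5 (ring-closing metathesis), then C3–OO (SN2) and C6–OO (epoxide perhydrolysis).
Enabling feature: in the 1,2-dioxane ring (O, O, C3, C4, C5, C6), C4–C5 is the one C–C bond whose two carbons can both be reduced to plain alkene carbons. C5 is a bare CH2, and the only heteroatom on C4, the γ-lactone oxygen, can be put back later by the C1 carboxyl group that hangs from C3.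
Forward: a C6 half (from 1-octadecyne) and a C3 half (from 1,3-propanediol and isopropenylmagnesium bromide) are joined through the O–O unit. The dioxine ring closes first by metathesis, the lactone ring second by iodolactonisation.
Stereochemistry: C6 comes from Sharpless epoxidation and invertive opening by H2O2. C3 comes from Sharpless kinetic resolution and invertive mesylate displacement. C4 comes from the carboxylate tethered at C3 (cis fusion). The transient C5 iodide centre is erased.

Key step: step 12

Remark on the structure: the target is taken as drawn, (3S,4S,6R) in the numbering above, which is (3R,4aS,7aS) in furo[3,2-c][1,2]dioxin-6-one numbering. The hexadecyl group lies on the same face of the dioxane as the lactone ring.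
Assumption: the acid-catalysed perhydrolysis of the trisubstituted epoxide is taken to occur at the tertiary carbon with inversion, in line with the trans opening of 1-alkylcycloalkene oxides.

Step 1
Reactants: 1 1-octadecyne
Product: 4 (E)-3-methylnonadec-2-en-1-ol, via alkenyldimethylalane 2 (not isolated), via lithium alkenylaluminate 3 (not isolated)
Conditions: AlMe3 (2 equiv), Cp2ZrCl2 (0.25 equiv), CH2Cl2, 0 °C to rt; volatiles removed; n-BuLi, hexane/THF, −78 to 0 °C; (CH2O)n, rt; 1 M HCl
Reagents that add atoms: trimethylaluminium, C[Al](C)C; paraformaldehyde (reacts as formaldehyde), C=O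
Why: Negishi zirconium-catalysed carboalumination adds CH3 and Al syn across the terminal alkyne with aluminium at the terminus, and hydroxymethylation of the derived aluminate keeps the alkene geometry, so the E trisubstituted allylic alcohol should form in one flask.

Step 2
Reactants: 4 (E)-3-methylnonadec-2-en-1-ol
Product: 5 [(2S,3S)-3-hexadecyl-3-methyloxiran-2-yl]methanol
Conditions: Ti(OiPr)4 (10 mol %), L-(+)-diethyl tartrate (12 mol %), t-BuOOH, 4 Å MS, CH2Cl2, −20 °C
Reagents that add atoms: tert-butyl hydroperoxide, CC(C)(C)OO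
Why: Sharpless asymmetric epoxidation of a geraniol-type (E)-3-methyl-2-alken-1-ol, in which the L-(+)-tartrate complex selects the alkene face and sets both epoxide carbons as 2S,3S by reagent control.

Step 3
Reactants: 5 [(2S,3S)-3-hexadecyl-3-methyloxiran-2-yl]methanol
Product: 6 (2S,3R)-3-hydroperoxy-3-methylnonadecane-1,2-diol
Conditions: H2O2 (dry ethereal solution, 10 equiv), H3PMo12O40 (3 mol %), Et2O, rt
Reagents that add atoms: hydrogen peroxide, OO
Why: Acid-catalysed perhydrolysis of an epoxide, in which the tertiary C3 carries the developing positive charge while C2 is deactivated by the neighbouring CH2OH, and H2O2 enters anti to the still-bound epoxide oxygen, so 3S is inverted to 3R (the future C6) and C2 is untouched.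

Step 4
Reactants: 7 1,3-propanediol
Product: 8 3-(tert-butyldimethylsilyloxy)propan-1-ol
Conditions: TBSCl (1 equiv), imidazole (1.1 equiv), diol (3 equiv), CH2Cl2/DMF, 0 °C to rt
Reagents that add atoms: tert-butyldimethylsilyl chloride, CC(C)(C)[Si](C)(C)Cl
Why: Routine silyl ether formation on a symmetrical diol used in excess, which leaves one primary hydroxyl free and involves no stereocentre.

Step 5
Reactants: 8 3-(tert-butyldimethylsilyloxy)propan-1-ol
Product: 9 3-(tert-butyldimethylsilyloxy)propanal
Conditions: TEMPO (10 mol %), PhI(OAc)2 (1.1 equiv), CH2Cl2, rt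
Reagents that add atoms: none
Why: Oxoammonium (TEMPO) oxidation stops at the aldehyde in anhydrous CH2Cl2 and is mild enough to avoid β-elimination of the silyloxy group.

Step 6
Reactants: 9 3-(tert-butyldimethylsilyloxy)propanal; 10 isopropenylmagnesium bromide
Product: 11 (±)-5-(tert-butyldimethylsilyloxy)-2-methylpent-1-en-3-ol
Conditions: THF, −78 to 0 °C; sat. aq NH4Cl
Reagents that add atoms: isopropenylmagnesium bromide (10), CC(=C)[Mg]Br
Why: Grignard 1,2-addition to the aldehyde builds the C3–C4 bond and gives the racemic isopropenyl carbinol, whose configuration is sorted out in the next step.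

Step 7
Reactants: 11 (±)-5-(tert-butyldimethylsilyloxy)-2-methylpent-1-en-3-ol
Product: 12 (3R)-5-(tert-butyldimethylsilyloxy)-2-methylpent-1-en-3-ol
Conditions: Ti(OiPr)4 (0.1 equiv), L-(+)-diisopropyl tartrate (0.15 equiv), t-BuOOH (0.6 equiv), 4 Å MS, CH2Cl2, −20 °C, run just past half conversion
Reagents that add atoms: none
Why: Sharpless kinetic resolution, in which the L-(+)-tartrate catalyst epoxidises the S enantiomer of a secondary allylic alcohol (OH > alkenyl > alkyl > H) much faster, 2-methyl-1-alken-3-ols being a favourable class, so the R alcohol should be recovered enantioenriched.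

Step 8
Reactants: 12 (3R)-5-(tert-butyldimethylsilyloxy)-2-methylpent-1-en-3-ol
Product: 13 (3R)-5-(tert-butyldimethylsilyloxy)-2-methylpent-1-en-3-yl methanesulfonate
Conditions: MsCl (1.2 equiv), Et3N (1.5 equiv), CH2Cl2, −20 °C; cold aqueous work-up, used crude at once
Reagents that add atoms: methanesulfonyl chloride, CS(=O)(=O)Cl
Why: Standard O-sulfonylation breaks no bond at C3, so the R configuration is kept, and low temperature with immediate use limits ionisation of the allylic mesylate.

Step 9
Reactants: 6 (2S,3R)-3-hydroperoxy-3-methylnonadecane-1,2-diol; 13 (3R)-5-(tert-butyldimethylsilyloxy)-2-methylpent-1-en-3-yl methanesulfonate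
Product: 15 (2S,3R)-3-{[(3S)-5-(tert-butyldimethylsilyloxy)-2-methylpent-1-en-3-yl]peroxy}-3-methylnonadecane-1,2-diol, via caesium peroxide 14 (not isolated)
Conditions: 6, 13 (1.5 equiv), Cs2CO3 (1.2 equiv, added last), DMF, 0 °C
Reagents that add atoms: none
Why: SN2 alkylation of a hydroperoxide anion by a secondary sulfonate, in which Cs2CO3 deprotonates only the OOH group, the α-effect nucleophile attacks C3 from the rear and inverts R to S, C6 is not touched, and any C3 or C6 epimer is now a diastereomer that chromatography can remove.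

Step 10
Reactants: 15 (2S,3R)-3-{[(3S)-5-(tert-butyldimethylsilyloxy)-2-methylpent-1-en-3-yl]peroxy}-3-methylnonadecane-1,2-diol
Product: 16 (2R)-2-{[(3S)-5-(tert-butyldimethylsilyloxy)-2-methylpent-1-en-3-yl]peroxy}-2-methyloctadecanal
Conditions: NaIO4 (1.5 equiv), THF/H2O, 0 °C to rt
Reagents that add atoms: none
Why: Malaprade glycol cleavage is neutral and specific for the 1,2-diol, spares the dialkyl peroxide, alkene and silyl ether, and gives an aldehyde whose α-carbon (C6) is quaternary and cannot epimerise.

Step 11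
Reactants: 16 (2R)-2-{[(3S)-5-(tert-butyldimethylsilyloxy)-2-methylpent-1-en-3-yl]peroxy}-2-methyloctadecanal
Product: 17 (3S)-5-(tert-butyldimethylsilyloxy)-2-methylpent-1-en-3-yl (3R)-3-methylnonadec-1-en-3-yl peroxide
Conditions: Ph3PCH3Br (1.3 equiv), KN(SiMe3)2 (1.2 equiv), THF, 0 °C; then 16, −78 to 0 °C
Reagents that add atoms: methyltriphenylphosphonium bromide, C[P+](c1ccccc1)(c1ccccc1)c1ccccc1.[Br-]
Why: Wittig methylenation of a peroxide-bearing aldehyde, in which carbonyl addition at −78 °C should outrun base-induced Kornblum–DeLaMare cleavage at C3–H and no stereocentre is affected.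

Step 12
Reactants: 17 (3S)-5-(tert-butyldimethylsilyloxy)-2-methylpent-1-en-3-yl (3R)-3-methylnonadec-1-en-3-yl peroxide
Product: 18 (3S,6R)-3-[2-(tert-butyldimethylsilyloxy)ethyl]-6-hexadecyl-4,6-dimethyl-3,6-dihydro-1,2-dioxine
Conditions: second-generation Grubbs catalyst RuCl2(=CHPh)(PCy3)(H2IMes) (10 mol %, two portions), CH2Cl2 (0.005 M), 40 °C, argon sparge
Reagents that add atoms: none
Why: The benzylidene exchanges with the monosubstituted vinyl group on C6 to place ruthenium on C5, this alkylidene adds [2+2] to the 1,1-disubstituted isopropenyl alkene at C4, and cycloreversion of the ruthenacyclobutane releases the C4=C5 alkene and Ru=CH2, which carries the chain with loss of ethylene. The closest known reactions are ring-closing metatheses of bis-allylic dialkyl peroxides to 3,6-dihydro-1,2-dioxines and of dienes to trisubstituted cyclohexenes next to quaternary carbons with N-heterocyclic-carbene ruthenium catalysts. The one ring closed is the six-membered dioxine (O1, O2, C3 to C6), formed by olefin metathesis with both new sp2 carbons inside the ring, so the alkene can only be cis within it. No stereocentre is created, and C3 (S) and C6 (R) persist because no bond to either is broken. Cyclisation must beat cross-metathesis dimerisation and O–O cleavage: high dilution, ethylene removal, full substitution at C6 (Thorpe–Ingold compression) and the gauche C–O–O–C geometry favour closure, while a dialkyl peroxide without O–H, shielded by quaternary C6 and branched C3, should offer divalent ruthenium and liberated PCy3 little purchase at 40 °C.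

Step 13
Reactants: 18 (3S,6R)-3-[2-(tert-butyldimethylsilyloxy)ethyl]-6-hexadecyl-4,6-dimethyl-3,6-dihydro-1,2-dioxine
Product: 19 2-[(3S,6R)-6-hexadecyl-4,6-dimethyl-3,6-dihydro-1,2-dioxin-3-yl]ethanol
Conditions: HF·pyridine, THF, 0 °C
Reagents that add atoms: none
Why: Fluoride-mediated desilylation under acidic rather than basic conditions avoids the Kornblum–DeLaMare opening that basic fluoride sources could trigger at the allylic C3–H of the dihydrodioxine.

Step 14
Reactants: 19 2-[(3S,6R)-6-hexadecyl-4,6-dimethyl-3,6-dihydro-1,2-dioxin-3-yl]ethanol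
Product: 21 2-[(3S,6R)-6-hexadecyl-4,6-dimethyl-3,6-dihydro-1,2-dioxin-3-yl]acetic acid, via peroxy aldehyde 20 (not isolated)
Conditions: TEMPO (20 mol %), PhI(OAc)2 (2.2 equiv), MeCN/H2O 1:1, rt
Reagents that add atoms: water, O
Why: TEMPO/PhI(OAc)2 oxidation in aqueous acetonitrile carries the primary alcohol through the aldehyde hydrate to the acid in a weakly acidic medium, so the β-peroxy aldehyde is short-lived and base-induced retro-oxa-Michael opening at C3 has no chance.

Step 15
Reactants: 21 2-[(3S,6R)-6-hexadecyl-4,6-dimethyl-3,6-dihydro-1,2-dioxin-3-yl]acetic acid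
Product: 22 (3R,4S,4aR,7aS)-3-hexadecyl-4-iodo-3,4a-dimethyl-7,7a-dihydro-4H-furo[3,2-c][1,2]dioxin-6-one (5-iodo lactone, iodine trans to the C4 lactone oxygen)
Conditions: I2 (3 equiv), KI, NaHCO3, Et2O/H2O, 0 °C to rt, dark
Reagents that add atoms: iodine, [I][I]
Why: Iodolactonisation of a γ,δ-unsaturated acid, in which reversible iodonium formation is productive only on the face opposite the C3 side chain and the carboxylate closes 5-exo at the more substituted C4 from its own face, which sets C4 with a cis-fused lactone and places iodine on C5 anti to it.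

Step 16
Reactants: 22 (3R,4S,4aR,7aS)-3-hexadecyl-4-iodo-3,4a-dimethyl-7,7a-dihydro-4H-furo[3,2-c][1,2]dioxin-6-one
Product: 23 (3R,4aS,7aS)-3-hexadecyl-3,4a-dimethyl-7,7a-dihydro-4H-furo[3,2-c][1,2]dioxin-6-one (CNP0079571.1)
Conditions: Bu3SnH (3 equiv, 0.3 M), Et3B (0.2 equiv)/air, toluene, 0 °C to rt
Reagents that add atoms: none
Why: Radical-chain deiodination, known for iodolactones fused to 1,2-dioxanes, in which iodine abstraction is far faster than stannyl attack on O–O, the ring geometry denies the C5 radical a collinear attack on the peroxide oxygen, and concentrated Bu3SnH quenches it to the C5 methylene, leaving C3, C4 and C6 unchanged.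

Compound list
1 | 1-octadecyne | CCCCCCCCCCCCCCCCC#C | starting material
2 | (E)-dimethyl(2-methyloctadec-1-en-1-yl)alane | CCCCCCCCCCCCCCCC/C(C)=C/[Al](C)C | intermediate
3 | lithium (E)-butyl(dimethyl)(2-methyloctadec-1-en-1-yl)aluminate | CCCCCCCCCCCCCCCC/C(C)=C/[Al-](C)(C)CCCC.[Li+] | intermediate
4 | (E)-3-methylnonadec-2-en-1-ol | CCCCCCCCCCCCCCCC/C(C)=C/CO | intermediate
5 | [(2S,3S)-3-hexadecyl-3-methyloxiran-2-yl]methanol | CCCCCCCCCCCCCCCC[C@]1(C)O[C@H]1CO | intermediate
6 | (2S,3R)-3-hydroperoxy-3-methylnonadecane-1,2-diol | CCCCCCCCCCCCCCCC[C@@](C)(OO)[C@@H](O)CO | intermediate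
7 | 1,3-propanediol | OCCCO | starting material
8 | 3-(tert-butyldimethylsilyloxy)propan-1-ol | OCCCO[Si](C)(C)C(C)(C)C | intermediate
9 | 3-(tert-butyldimethylsilyloxy)propanal | O=CCCO[Si](C)(C)C(C)(C)C | intermediate
10 | isopropenylmagnesium bromide | CC(=C)[Mg]Br | starting material
11 | (±)-5-(tert-butyldimethylsilyloxy)-2-methylpent-1-en-3-ol | C=C(C)C(O)CCO[Si](C)(C)C(C)(C)C | intermediate
12 | (3R)-5-(tert-butyldimethylsilyloxy)-2-methylpent-1-en-3-ol | C=C(C)[C@@H](CCO[Si](C)(C)C(C)(C)C)O | intermediate
13 | (3R)-5-(tert-butyldimethylsilyloxy)-2-methylpent-1-en-3-yl methanesulfonate | C=C(C)[C@@H](CCO[Si](C)(C)C(C)(C)C)OS(C)(=O)=O | intermediate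
14 | caesium (2S,3R)-1,2-dihydroxy-3-methylnonadecan-3-yl peroxide | CCCCCCCCCCCCCCCC[C@@](C)(O[O-])[C@@H](O)CO.[Cs+] | intermediate
15 | (2S,3R)-3-{[(3S)-5-(tert-butyldimethylsilyloxy)-2-methylpent-1-en-3-yl]peroxy}-3-methylnonadecane-1,2-diol | C=C(C)[C@H](CCO[Si](C)(C)C(C)(C)C)OO[C@](C)(CCCCCCCCCCCCCCCC)[C@@H](O)CO | intermediate
16 | (2R)-2-{[(3S)-5-(tert-butyldimethylsilyloxy)-2-methylpent-1-en-3-yl]peroxy}-2-methyloctadecanal | C=C(C)[C@H](CCO[Si](C)(C)C(C)(C)C)OO[C@](C)(CCCCCCCCCCCCCCCC)C=O | intermediate
17 | (3S)-5-(tert-butyldimethylsilyloxy)-2-methylpent-1-en-3-yl (3R)-3-methylnonadec-1-en-3-yl peroxide | C=C(C)[C@H](CCO[Si](C)(C)C(C)(C)C)OO[C@](C)(CCCCCCCCCCCCCCCC)C=C | intermediate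
18 | (3S,6R)-3-[2-(tert-butyldimethylsilyloxy)ethyl]-6-hexadecyl-4,6-dimethyl-3,6-dihydro-1,2-dioxine | CCCCCCCCCCCCCCCC[C@]1(C)C=C(C)[C@H](CCO[Si](C)(C)C(C)(C)C)OO1 | intermediate
19 | 2-[(3S,6R)-6-hexadecyl-4,6-dimethyl-3,6-dihydro-1,2-dioxin-3-yl]ethanol | CCCCCCCCCCCCCCCC[C@]1(C)C=C(C)[C@H](CCO)OO1 | intermediate
20 | 2-[(3S,6R)-6-hexadecyl-4,6-dimethyl-3,6-dihydro-1,2-dioxin-3-yl]acetaldehyde | CCCCCCCCCCCCCCCC[C@]1(C)C=C(C)[C@H](CC=O)OO1 | intermediate
21 | 2-[(3S,6R)-6-hexadecyl-4,6-dimethyl-3,6-dihydro-1,2-dioxin-3-yl]acetic acid | CCCCCCCCCCCCCCCC[C@]1(C)C=C(C)[C@H](CC(=O)O)OO1 | intermediate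
22 | (3R,4S,4aR,7aS)-3-hexadecyl-4-iodo-3,4a-dimethyl-7,7a-dihydro-4H-furo[3,2-c][1,2]dioxin-6-one | CCCCCCCCCCCCCCCC[C@]1(C)[C@@H](I)[C@]2(C)OC(=O)C[C@@H]2OO1 | intermediate
23 | (3R,4aS,7aS)-3-hexadecyl-3,4a-dimethyl-7,7a-dihydro-4H-furo[3,2-c][1,2]dioxin-6-one | CCCCCCCCCCCCCCCC[C@]1(C)C[C@]2(C)OC(=O)C[C@@H]2OO1 | target

Total step count: 16 (C6 branch steps 1–3, C3 branch steps 4–8, common line steps 9–16).
Longest linear sequence: 13 steps (steps 4–16).

Steps most likely to fail

Step 9. The hindered tertiary peroxide anion may attack too slowly. The allylic mesylate would then be lost to elimination (conjugated diene), SN2′ attack or ionisation with erosion at C3. Meanwhile the β-hydroxy hydroperoxide could be consumed by base-induced Grob-type C–C cleavage. The fallback forms the C3–O bond by conjugate addition instead of displacement and sets out from hydroperoxide 6.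
- Methacrolein and Ph3P=CHCHO give (E)-4-methylpenta-2,4-dienal F1.
- F1 takes up 6 at C3 under iminium catalysis (diarylprolinol silyl ether plus a carboxylic acid). This is the catalytic enantioselective peroxidation of enals, with the catalyst enantiomer chosen for 3S. It gives (3S)-3-{[(2S,3R)-1,2-dihydroxy-3-methylnonadecan-3-yl]peroxy}-4-methylpent-4-enal F2.
- Pinnick oxidation (NaClO2, NaH2PO4, 2-methyl-2-butene) gives the corresponding pent-4-enoic acid F3.
- NaIO4 cleaves the diol to (3S)-4-methyl-3-{[(2R)-2-methyl-1-oxooctadecan-2-yl]peroxy}pent-4-enoic acid F4.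
- Excess Ph3P=CH2 gives (3S)-4-methyl-3-{[(3R)-3-methylnonadec-1-en-3-yl]peroxy}pent-4-enoic acid F5.
- Ring-closing metathesis of F5 under the conditions of step 12 forms the same C4=C5 bond and the same ring, and the route is rejoined at acid 21.

Step 12. Both alkenes are hindered. Slow loading next to quaternary C6 may let catalyst decay, dimerisation, or O–O cleavage by ruthenium or free phosphine overtake ring closure. The fallback is a relay ring-closing metathesis that keeps the C4=C5 disconnection and sets out from aldehyde 16.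
- Wittig reaction with Ph3P=CH(CH2)3CH=CH2 (from hex-5-enyltriphenylphosphonium bromide and KN(SiMe3)2) gives (3S)-5-(tert-butyldimethylsilyloxy)-2-methylpent-1-en-3-yl (6Z,8R)-8-methyltetracosa-1,6-dien-8-yl peroxide F6.
- The catalyst loads on the unhindered terminal alkene and expels cyclopentene, which places it directly on C5. It then closes onto the isopropenyl group.
- The route is rejoined at dihydrodioxine 18.

Step 3. The opening may drift towards a free tertiary cation, with loss of configuration at the future C6. It could also divert to attack at C2 or to a pinacol-type shift. The fallback gives up control at C6 and lets the enantioenriched C3 centre resolve it. It sets out from mesylate 13.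
- Purchased 2-octadecanone and vinylmagnesium bromide give racemic 3-methylnonadec-1-en-3-ol F7.
- H2O2 with catalytic H2SO4 converts F7 into racemic 3-hydroperoxy-3-methylnonadec-1-ene F8.
- Cs2CO3/DMF alkylation of F8 with 13 gives 17 directly, together with its 6S epimer F9, so steps 10 and 11 fall away.
- The pair is ring-closed as in step 12, and 18 is separated by chromatography from the (3S,6S)-dihydrodioxine F10.
- The route is rejoined at 18, at the cost of half the material.

Further compounds
F1 | step 9 | (E)-4-methylpenta-2,4-dienal | C=C(C)/C=C/C=O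
F2 | step 9 | (3S)-3-{[(2S,3R)-1,2-dihydroxy-3-methylnonadecan-3-yl]peroxy}-4-methylpent-4-enal | C=C(C)[C@H](CC=O)OO[C@](C)(CCCCCCCCCCCCCCCC)[C@@H](O)CO
F3 | step 9 | (3S)-3-{[(2S,3R)-1,2-dihydroxy-3-methylnonadecan-3-yl]peroxy}-4-methylpent-4-enoic acid | C=C(C)[C@H](CC(=O)O)OO[C@](C)(CCCCCCCCCCCCCCCC)[C@@H](O)CO
F4 | step 9 | (3S)-4-methyl-3-{[(2R)-2-methyl-1-oxooctadecan-2-yl]peroxy}pent-4-enoic acid | C=C(C)[C@H](CC(=O)O)OO[C@](C)(CCCCCCCCCCCCCCCC)C=O
F5 | step 9 | (3S)-4-methyl-3-{[(3R)-3-methylnonadec-1-en-3-yl]peroxy}pent-4-enoic acid | C=C(C)[C@H](CC(=O)O)OO[C@](C)(CCCCCCCCCCCCCCCC)C=C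
F6 | step 12 | (3S)-5-(tert-butyldimethylsilyloxy)-2-methylpent-1-en-3-yl (6Z,8R)-8-methyltetracosa-1,6-dien-8-yl peroxide | C=C(C)[C@H](CCO[Si](C)(C)C(C)(C)C)OO[C@](C)(CCCCCCCCCCCCCCCC)/C=C\CCCC=C
F7 | step 3 | racemic 3-methylnonadec-1-en-3-ol | C=CC(C)(O)CCCCCCCCCCCCCCCC
F8 | step 3 | racemic 3-hydroperoxy-3-methylnonadec-1-ene | C=CC(C)(OO)CCCCCCCCCCCCCCCC
F9 | step 3 | (3S)-5-(tert-butyldimethylsilyloxy)-2-methylpent-1-en-3-yl (3S)-3-methylnonadec-1-en-3-yl peroxide | C=C(C)[C@H](CCO[Si](C)(C)C(C)(C)C)OO[C@@](C)(CCCCCCCCCCCCCCCC)C=C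
F10 | step 3 | (3S,6S)-3-[2-(tert-butyldimethylsilyloxy)ethyl]-6-hexadecyl-4,6-dimethyl-3,6-dihydro-1,2-dioxine | CCCCCCCCCCCCCCCC[C@@]1(C)C=C(C)[C@H](CCO[Si](C)(C)C(C)(C)C)OO1
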